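**Plan**

- Retrosynthetic cuts: the enol-lactone C–O bond (gives an aryl carboxylic acid and a ring-A aldehyde); the thiazine C–N and C–S bonds (gives a 2-methoxy-1,4-naphthoquinone and hypotaurine); in ring A, the bond from the aryl-bearing quaternary carbon to the carbon that carries the formyl-level carbon, together with the ring C=C between the methyl-bearing carbon and its CH neighbour (gives a β-aryl enone and ethyl acetoacetate); and the aryl–alkenyl bond (Heck).
- Enabling feature: in ring A the carbon bearing the enol-ester CH lies between the methyl-bearing sp2 carbon and the quaternary benzylic carbon. It is the α-carbon of a disguised acetoacetate (methyl-bearing carbon = ketone carbon, enol-ester CH = ester carbon). Ring A is therefore acetoacetate plus Ar(Me)C=CH–COMe by Michael addition and aldol condensation; the extra ring C=O is a helper that is removed afterwards.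
- Forward order: 6-carboxy-1-tetralone → ortho-iodide → regiodefined 1,2,4-trimethoxynaphthalene → Heck enone → ring A annulation → removal of the helper ketone and ester-to-aldehyde reduction → quinone → thiazine dioxide ring → enol-lactone ring last.
- Stereochemistry: the single quaternary stereocentre is set in the annulation by a cinchona primary-amine catalyst. The N/S orientation of the thiazine is fixed by the tetralone carbonyl through the 2-methoxy group of the quinone.

Key step: step 6

Remark: which pseudo-enantiomer of the amine catalyst gives the required sense at the quaternary carbon must be found by experiment (the quinine-derived one is written); this carbon is R in 10–15 and 17–20 and S in 21 only because the CIP priorities change, not the spatial arrangement.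

Step 1
Reactants: 1 5-oxo-5,6,7,8-tetrahydronaphthalene-2-carboxylic acid
Product: 2 3-iodo-5-oxo-5,6,7,8-tetrahydronaphthalene-2-carboxylic acid
Conditions: Pd(OAc)2 (10 mol %), PhI(OAc)2, I2, DMF, 100 °C
Reagents that add atoms: iodine, II
Why: Carboxylate-directed ortho C–H palladation and iodination by IOAc (formed from PhI(OAc)2 and I2) should functionalize the less hindered ortho position (flanked by H, not by the ring CH2), while the electron-poor ring resists ordinary electrophilic iodination.

Step 2
Reactants: 2 3-iodo-5-oxo-5,6,7,8-tetrahydronaphthalene-2-carboxylic acid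
Product: 3 tert-butyl 3-iodo-5-oxo-5,6,7,8-tetrahydronaphthalene-2-carboxylate
Conditions: Cl3CC(=NH)Ot-Bu, BF3·OEt2 (cat.), CH2Cl2/cyclohexane, 25 °C
Reagents that add atoms: tert-butyl 2,2,2-trichloroacetimidate, CC(C)(C)OC(=N)C(Cl)(Cl)Cl
Why: Acid-catalysed O-alkylation of the carboxylic acid by the imidate (tert-butyl ester formation) avoids acyl substitution at the hindered ortho-iodo carboxyl and leaves the ketone untouched.

Step 3
Reactants: 3 tert-butyl 3-iodo-5-oxo-5,6,7,8-tetrahydronaphthalene-2-carboxylate
Product: 4 tert-butyl 6-hydroxy-3-iodo-5,8-dioxo-5,8-dihydronaphthalene-2-carboxylate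
Conditions: t-BuOK, O2 (1 atm), t-BuOH, 25 °C; then aq HCl
Reagents that add atoms: dioxygen, O=O
Why: Base-mediated autoxidation of a 1-tetralone (enolate oxygenation, aromatization, further oxidation) is the classical route to 2-hydroxy-1,4-naphthoquinones and places the hydroxyl on the former α-carbon next to the former ketone, which later fixes the position of nitrogen.

Step 4
Reactants: 4 tert-butyl 6-hydroxy-3-iodo-5,8-dioxo-5,8-dihydronaphthalene-2-carboxylate
Product: 6 tert-butyl 3-iodo-5,6,8-trimethoxynaphthalene-2-carboxylate, via naphthalenetriol 5 (not isolated)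
Conditions: Na2S2O4, THF/H2O, N2, 25 °C; then KOH (aq), Me2SO4, Bu4NBr (cat.), 25 °C
Reagents that add atoms: dimethyl sulfate, COS(=O)(=O)OC
Why: Reductive methylation (dithionite reduction to the triol, then Williamson O-methylation) masks the quinone as a robust 1,2,4-trimethoxynaphthalene for the later base, hydride and sulfur chemistry.

Step 5
Reactants: 6 tert-butyl 3-iodo-5,6,8-trimethoxynaphthalene-2-carboxylate; 7 (E)-pent-3-en-2-one
Product: 8 tert-butyl 5,6,8-trimethoxy-3-[(2E)-4-oxopent-2-en-2-yl]naphthalene-2-carboxylate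
Conditions: Pd(OAc)2 (5 mol %), Bu4NCl, NaHCO3, DMF, 80 °C
Reagents that add atoms: none
Why: Heck reaction under ligand-free phase-transfer conditions: aryl-Pd should add to the β-carbon of the enone and syn β-hydride elimination should give the conjugated E-configured β-aryl-β-methyl enone.

Step 6
Reactants: 8 tert-butyl 5,6,8-trimethoxy-3-[(2E)-4-oxopent-2-en-2-yl]naphthalene-2-carboxylate; 9 ethyl acetoacetate
Product: 11 tert-butyl 3-[(1R)-2-(ethoxycarbonyl)-1,3-dimethyl-5-oxocyclohex-3-en-1-yl]-5,6,8-trimethoxynaphthalene-2-carboxylate, via Michael adduct 10 (not isolated)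
Conditions: 9-amino-9-deoxy-epi-quinine (20 mol %), 2-FC6H4CO2H (40 mol %), 9 (3 equiv), PhMe, 9 kbar, 50 °C; then 1 bar, 70 °C
Reagents that add atoms: none
Why: Proposed new method: the primary amine condenses with the methyl ketone of 8 to an iminium ion, the enol of 9 adds to its β-carbon to make the quaternary C–C bond (adduct 10), and the enamine of the acetonyl arm then attacks the acetoacetate ketone and loses water (intramolecular aldol condensation) to make the ring C=C bond. The closest known reactions are the acid- or base-mediated annulation of acetoacetates with β,β-dialkyl enones to 4-oxocyclohex-2-ene-1-carboxylates, primary-amine-catalysed Robinson-type annulations of β-keto esters with β-monosubstituted enones, and high-pressure iminium-catalysed Michael additions of nitroalkanes to β,β-disubstituted enones; new is their combination on a β-aryl-β-methyl enone with a β-keto ester. Ring A closes by 6-(enolendo)-exo-trig attack of the enamine carbon on the ketone, followed by dehydration. The aryl-bearing quaternary carbon is set by the cinchona amine, which shields one face of the iminium ion and, because the Michael step is reversible while cyclodehydration is not, also selects the matching adduct at ring closure; the ester-bearing carbon is epimerizable, is expected as a mixture and later becomes sp2. The step needs 1,4- over 1,2-addition (secured by iminium activation and the soft β-dicarbonyl nucleophile) and the correct aldol regiochemistry (secured because the acetoacetate unit is held as its enol or enaminoester, so only the acetonyl methyl acts as nucleophile); high pressure should offset the congestion at the ortho-substituted β-carbon.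

Step 7
Reactants: 11 tert-butyl 3-[(1R)-2-(ethoxycarbonyl)-1,3-dimethyl-5-oxocyclohex-3-en-1-yl]-5,6,8-trimethoxynaphthalene-2-carboxylate
Product: 12 tert-butyl 3-[(9R)-8-(ethoxycarbonyl)-7,9-dimethyl-1,4-dithiaspiro[4.5]dec-6-en-9-yl]-5,6,8-trimethoxynaphthalene-2-carboxylate
Conditions: HS(CH2)2SH, Zn(OTf)2, CH2Cl2, 25 °C
Reagents that add atoms: ethane-1,2-dithiol, SCCS
Why: Lewis-acid-promoted dithioketalization of the enone carbonyl (1,2-addition is favoured because the β-carbon is fully substituted) turns the helper ketone into a group removable under neutral conditions; both esters should tolerate Zn(OTf)2.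

Step 8
Reactants: 12 tert-butyl 3-[(9R)-8-(ethoxycarbonyl)-7,9-dimethyl-1,4-dithiaspiro[4.5]dec-6-en-9-yl]-5,6,8-trimethoxynaphthalene-2-carboxylate
Product: 13 tert-butyl 3-[(1R)-2-(ethoxycarbonyl)-1,3-dimethylcyclohex-3-en-1-yl]-5,6,8-trimethoxynaphthalene-2-carboxylate
Conditions: Raney Ni (W-2, deactivated in refluxing acetone), EtOH, 25–60 °C
Reagents that add atoms: none
Why: Raney Ni desulfurization (C–S hydrogenolysis) replaces the dithiolane by CH2; deactivated Ni should spare the trisubstituted alkene, and a shift of the alkene into conjugation with the ester would be harmless because both isomers lead to the same dienol later.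

Step 9
Reactants: 13 tert-butyl 3-[(1R)-2-(ethoxycarbonyl)-1,3-dimethylcyclohex-3-en-1-yl]-5,6,8-trimethoxynaphthalene-2-carboxylate
Product: 14 tert-butyl 3-[(1R)-2-formyl-1,3-dimethylcyclohex-3-en-1-yl]-5,6,8-trimethoxynaphthalene-2-carboxylate
Conditions: i-Bu2AlH (1.1 equiv), PhMe, −78 °C; then aq potassium sodium tartrate
Reagents that add atoms: none
Why: Partial ester reduction by i-Bu2AlH at low temperature (stable tetrahedral aluminate) should stop at the aldehyde, while the hindered aryl tert-butyl ester is left intact.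

Step 10
Reactants: 14 tert-butyl 3-[(1R)-2-formyl-1,3-dimethylcyclohex-3-en-1-yl]-5,6,8-trimethoxynaphthalene-2-carboxylate
Product: 15 tert-butyl 3-[(1R)-2-formyl-1,3-dimethylcyclohex-3-en-1-yl]-6-methoxy-5,8-dioxo-5,8-dihydronaphthalene-2-carboxylate
Conditions: (NH4)2Ce(NO3)6 (2.5 equiv), MeCN/H2O, 0 °C
Reagents that add atoms: water, O
Why: Oxidative demethylation of the para-dimethoxy pair (single-electron oxidation, attack of water, loss of methanol) should give the 2-methoxy-1,4-quinone, the remaining methoxy group serving as the regiochemical marker.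

Step 11
Reactants: 15 tert-butyl 3-[(1R)-2-formyl-1,3-dimethylcyclohex-3-en-1-yl]-6-methoxy-5,8-dioxo-5,8-dihydronaphthalene-2-carboxylate; 16 hypotaurine (2-aminoethanesulfinic acid)
Product: 19 tert-butyl 7-[(1R)-2-formyl-1,3-dimethylcyclohex-3-en-1-yl]-5,10-dioxo-3,4,5,10-tetrahydro-2H-naphtho[2,3-b][1,4]thiazine-8-carboxylate 1,1-dioxide, via aminoquinone sulfinic acid 17 (not isolated), via thiazine-fused hydroquinone 18 (not isolated)
Conditions: 16 (1.5 equiv), EtOH/MeCN/H2O, air, 25 °C
Reagents that add atoms: none
Why: Hypotaurine annulation of a quinone: addition–elimination of the amine at the methoxy-bearing carbon, intramolecular sulfa-Michael addition of the sulfinate (six-membered ring) and air oxidation; the methoxy group dictates that N ends next to the former tetralone carbonyl and S on the other quinone carbon.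

Step 12
Reactants: 19 tert-butyl 7-[(1R)-2-formyl-1,3-dimethylcyclohex-3-en-1-yl]-5,10-dioxo-3,4,5,10-tetrahydro-2H-naphtho[2,3-b][1,4]thiazine-8-carboxylate 1,1-dioxide
Product: 21 target enol lactone CNP0348176.1 (S-configured quaternary carbon), via carboxylic acid 20 (not isolated)
Conditions: CF3CO2H/CH2Cl2, 25 °C; then (CF3CO)2O, 0 → 25 °C; aq NaHCO3
Reagents that add atoms: none
Why: Acidolysis of the tert-butyl ester, then dehydrative enol lactonization: the mixed trifluoroacetic anhydride of the aryl acid should acylate the oxygen of the conjugated dienol of the β,γ-unsaturated aldehyde (seven-membered ring), giving the enol ester with the ring C=C already in place and the quaternary stereocentre untouched.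

**Compound list**

1 | 5-oxo-5,6,7,8-tetrahydronaphthalene-2-carboxylic acid | O=C1CCCc2cc(C(=O)O)ccc12 | starting material
2 | 3-iodo-5-oxo-5,6,7,8-tetrahydronaphthalene-2-carboxylic acid | O=C1CCCc2cc(C(=O)O)c(I)cc12 | intermediate
3 | tert-butyl 3-iodo-5-oxo-5,6,7,8-tetrahydronaphthalene-2-carboxylate | O=C1CCCc2cc(C(=O)OC(C)(C)C)c(I)cc12 | intermediate
4 | tert-butyl 6-hydroxy-3-iodo-5,8-dioxo-5,8-dihydronaphthalene-2-carboxylate | O=C1C(O)=CC(=O)c2cc(C(=O)OC(C)(C)C)c(I)cc12 | intermediate
5 | tert-butyl 5,6,8-trihydroxy-3-iodonaphthalene-2-carboxylate (not isolated) | Oc1c(O)cc(O)c2cc(C(=O)OC(C)(C)C)c(I)cc12 | intermediate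
6 | tert-butyl 3-iodo-5,6,8-trimethoxynaphthalene-2-carboxylate | COc1c(OC)cc(OC)c2cc(C(=O)OC(C)(C)C)c(I)cc12 | intermediate
7 | (E)-pent-3-en-2-one | C/C=C/C(C)=O | starting material
8 | tert-butyl 5,6,8-trimethoxy-3-[(2E)-4-oxopent-2-en-2-yl]naphthalene-2-carboxylate | COc1c(OC)cc(OC)c2cc(C(=O)OC(C)(C)C)c(/C(C)=C/C(C)=O)cc12 | intermediate
9 | ethyl acetoacetate (ethyl 3-oxobutanoate) | CCOC(=O)CC(C)=O | starting material
10 | ethyl (3R)-2-acetyl-3-[3-(tert-butoxycarbonyl)-5,7,8-trimethoxynaphthalen-2-yl]-3-methyl-5-oxohexanoate (Michael adduct, not isolated) | CCOC(=O)C(C(C)=O)[C@@](C)(CC(C)=O)c1cc2c(OC)c(OC)cc(OC)c2cc1C(=O)OC(C)(C)C | intermediate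
11 | tert-butyl 3-[(1R)-2-(ethoxycarbonyl)-1,3-dimethyl-5-oxocyclohex-3-en-1-yl]-5,6,8-trimethoxynaphthalene-2-carboxylate (epimers at the ester-bearing carbon) | CCOC(=O)C1C(C)=CC(=O)C[C@@]1(C)c1cc2c(OC)c(OC)cc(OC)c2cc1C(=O)OC(C)(C)C | intermediate
12 | tert-butyl 3-[(9R)-8-(ethoxycarbonyl)-7,9-dimethyl-1,4-dithiaspiro[4.5]dec-6-en-9-yl]-5,6,8-trimethoxynaphthalene-2-carboxylate | CCOC(=O)C1C(C)=CC3(SCCS3)C[C@@]1(C)c1cc2c(OC)c(OC)cc(OC)c2cc1C(=O)OC(C)(C)C | intermediate
13 | tert-butyl 3-[(1R)-2-(ethoxycarbonyl)-1,3-dimethylcyclohex-3-en-1-yl]-5,6,8-trimethoxynaphthalene-2-carboxylate | CCOC(=O)C1C(C)=CCC[C@@]1(C)c1cc2c(OC)c(OC)cc(OC)c2cc1C(=O)OC(C)(C)C | intermediate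
14 | tert-butyl 3-[(1R)-2-formyl-1,3-dimethylcyclohex-3-en-1-yl]-5,6,8-trimethoxynaphthalene-2-carboxylate | O=CC1C(C)=CCC[C@@]1(C)c1cc2c(OC)c(OC)cc(OC)c2cc1C(=O)OC(C)(C)C | intermediate
15 | tert-butyl 3-[(1R)-2-formyl-1,3-dimethylcyclohex-3-en-1-yl]-6-methoxy-5,8-dioxo-5,8-dihydronaphthalene-2-carboxylate | O=CC1C(C)=CCC[C@@]1(C)c1cc2C(=O)C(OC)=CC(=O)c2cc1C(=O)OC(C)(C)C | intermediate
16 | hypotaurine (2-aminoethanesulfinic acid) | NCCS(=O)O | starting material
17 | tert-butyl 3-[(1R)-2-formyl-1,3-dimethylcyclohex-3-en-1-yl]-5,8-dioxo-6-[(2-sulfinoethyl)amino]-5,8-dihydronaphthalene-2-carboxylate (not isolated) | O=CC1C(C)=CCC[C@@]1(C)c1cc2C(=O)C(NCCS(=O)O)=CC(=O)c2cc1C(=O)OC(C)(C)C | intermediate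
18 | tert-butyl 7-[(1R)-2-formyl-1,3-dimethylcyclohex-3-en-1-yl]-5,10-dihydroxy-3,4-dihydro-2H-naphtho[2,3-b][1,4]thiazine-8-carboxylate 1,1-dioxide (not isolated) | O=CC1C(C)=CCC[C@@]1(C)c1cc2c(O)c3NCCS(=O)(=O)c3c(O)c2cc1C(=O)OC(C)(C)C | intermediate
19 | tert-butyl 7-[(1R)-2-formyl-1,3-dimethylcyclohex-3-en-1-yl]-5,10-dioxo-3,4,5,10-tetrahydro-2H-naphtho[2,3-b][1,4]thiazine-8-carboxylate 1,1-dioxide | O=CC1C(C)=CCC[C@@]1(C)c1cc2C(=O)C3=C(C(=O)c2cc1C(=O)OC(C)(C)C)S(=O)(=O)CCN3 | intermediate
20 | 7-[(1R)-2-formyl-1,3-dimethylcyclohex-3-en-1-yl]-5,10-dioxo-3,4,5,10-tetrahydro-2H-naphtho[2,3-b][1,4]thiazine-8-carboxylic acid 1,1-dioxide (not isolated) | O=CC1C(C)=CCC[C@@]1(C)c1cc2C(=O)C3=C(C(=O)c2cc1C(=O)O)S(=O)(=O)CCN3 | intermediate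
21 | CNP0348176.1: the (S)-enol lactone in which the carboxyl group of 20 is esterified by the dienol oxygen of its formyl group (seven-membered benzoxepinone fused to the methylcyclohexadiene ring A and to the thiazine-dioxide quinone) | CC1=CCC[C@]2(C)C1=COC(=O)c1cc3c(cc12)C(=O)C1=C(C3=O)S(=O)(=O)CCN1 | target

Total step count: 12. Longest linear sequence: 12 steps (from 1).

**Steps most likely to fail**

Step 6 (key step). The conjugate addition may stall at the congested, ortho-substituted β-carbon, may revert faster than the ring closes, or may proceed with poor facial selectivity. The fallback uses known chemistry, builds ring A through different bonds and never forms the helper ketone; it sets out from 6 and returns at 14. Pd-catalysed α-arylation of propanal with 6 (Pd(OAc)2, rac-BINAP, Cs2CO3, dioxane, 80 °C) would give the racemic α-aryl propanal F1. An enamine-catalysed asymmetric Robinson annulation of this α-branched aldehyde with pent-1-en-3-one (chiral proline-derived sulfonamide or primary-amine catalyst) would set the quaternary centre and give the 4-aryl-2,4-dimethylcyclohexenone F2. Luche reduction (NaBH4, CeCl3·7H2O, MeOH) would give the allylic alcohol F3, and O-alkylation (KH, Bu3SnCH2I, THF) the stannylmethyl ether F4. Tin–lithium exchange (n-BuLi, THF, −78 °C) with [2,3]-Wittig–Still rearrangement would transfer the CH2O unit to the carbon next to the quaternary centre and move the alkene to the required position, giving the homoallylic alcohol F5. Dess–Martin oxidation of F5 would give 14.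

Step 12. Closure of the seven-membered enol lactone may be outrun by intermolecular acylation or by acylation at nitrogen, and the quinone may degrade in the acylating medium. The fallback closes the lactone before the quinone is unveiled; it sets out from 14 and returns at 21. Acidolysis of 14 (CF3CO2H, CH2Cl2) would give the aldehyde acid F6. Base-mediated lactonization through the mixed anhydride (2,4,6-trichlorobenzoyl chloride, Et3N, DMAP; O-acylation of the dienolate) would give the trimethoxy enol lactone F7. Oxidative demethylation ((NH4)2Ce(NO3)6, MeCN/H2O, 0 °C) would give the methoxyquinone enol lactone F8, and hypotaurine annulation of F8 as in step 11 would give 21.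

Step 5. Insertion of the internal alkene at the hindered ortho-substituted aryl iodide may be slow, and β-hydride elimination may deliver the non-conjugated alkene isomer. The fallback replaces the Heck reaction by an alkyne route; it sets out from 6 and returns at 8. Sonogashira coupling of 6 with but-3-yn-2-ol (Pd(PPh3)2Cl2, CuI, Et3N) would give the propargylic alcohol F9, and MnO2 oxidation the ynone F10. Conjugate addition of Me2CuLi (THF, −78 °C), followed by iodine-catalysed equilibration of the alkene geometry, would give 8.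

Further compounds
F1 | step 6 | tert-butyl 5,6,8-trimethoxy-3-(1-oxopropan-2-yl)naphthalene-2-carboxylate (racemic) | CC(C=O)c1cc2c(OC)c(OC)cc(OC)c2cc1C(=O)OC(C)(C)C
F2 | step 6 | tert-butyl 3-[(1R)-1,3-dimethyl-4-oxocyclohex-2-en-1-yl]-5,6,8-trimethoxynaphthalene-2-carboxylate | CC1=C[C@@](C)(CCC1=O)c1cc2c(OC)c(OC)cc(OC)c2cc1C(=O)OC(C)(C)C
F3 | step 6 | tert-butyl 3-[(1R)-4-hydroxy-1,3-dimethylcyclohex-2-en-1-yl]-5,6,8-trimethoxynaphthalene-2-carboxylate (carbinol epimers) | CC1=C[C@@](C)(CCC1O)c1cc2c(OC)c(OC)cc(OC)c2cc1C(=O)OC(C)(C)C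
F4 | step 6 | tert-butyl 3-{(1R)-1,3-dimethyl-4-[(tributylstannyl)methoxy]cyclohex-2-en-1-yl}-5,6,8-trimethoxynaphthalene-2-carboxylate | CC1=C[C@@](C)(CCC1OC[Sn](CCCC)(CCCC)CCCC)c1cc2c(OC)c(OC)cc(OC)c2cc1C(=O)OC(C)(C)C
F5 | step 6 | tert-butyl 3-[(1R)-2-(hydroxymethyl)-1,3-dimethylcyclohex-3-en-1-yl]-5,6,8-trimethoxynaphthalene-2-carboxylate | OCC1C(C)=CCC[C@@]1(C)c1cc2c(OC)c(OC)cc(OC)c2cc1C(=O)OC(C)(C)C
F6 | step 12 | 3-[(1R)-2-formyl-1,3-dimethylcyclohex-3-en-1-yl]-5,6,8-trimethoxynaphthalene-2-carboxylic acid | O=CC1C(C)=CCC[C@@]1(C)c1cc2c(OC)c(OC)cc(OC)c2cc1C(=O)O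
F7 | step 12 | (S)-enol lactone of F6 (ring system of 21 with a 1,2,4-trimethoxynaphthalene in place of the thiazine-fused quinone) | CC1=CCC[C@]2(C)C1=COC(=O)c1cc3c(OC)cc(OC)c(OC)c3cc12
F8 | step 12 | (S)-enol lactone with a 2-methoxy-1,4-naphthoquinone in place of the thiazine-fused quinone | CC1=CCC[C@]2(C)C1=COC(=O)c1cc3C(=O)C=C(OC)C(=O)c3cc12
F9 | step 5 | tert-butyl 3-(3-hydroxybut-1-yn-1-yl)-5,6,8-trimethoxynaphthalene-2-carboxylate | CC(O)C#Cc1cc2c(OC)c(OC)cc(OC)c2cc1C(=O)OC(C)(C)C
F10 | step 5 | tert-butyl 5,6,8-trimethoxy-3-(3-oxobut-1-yn-1-yl)naphthalene-2-carboxylate | CC(=O)C#Cc1cc2c(OC)c(OC)cc(OC)c2cc1C(=O)OC(C)(C)C
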